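At the reading after 10 d, what mattered was how much of the L charge could still be Q, so I began from the flasks and the earlier runs.

| setting | winter | spring | grey | green |
|---|---|---|---|---|
| L | 0.12 M | 0.19 M | 0.25 M | 0.25 M |
| G | 0.075 M | 0.075 M | 0.0750 M | 0.0750 M |
| temperature | 0 °C | 20 °C | 5 °C | 35 °C |
| remark | run made earlier | run made earlier |  |  |
| time |  |  | 10 d | 10 d |

| run | time / d | Q / % |
|---|---|---|
| winter | 0.500 | 2.5 |
| winter | 1.67 | 1.6 |
| winter | 3.00 | 2.2 |
| winter | 4.00 | 0 |
| winter | 6.00 | 2.4 |
| winter | 8.00 | 0 |
| winter | 10.0 | 1.1 |
| spring | 0.250 | 2.4 |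
| spring | 0.833 | 6.8 |
| spring | 1.25 | 14.5 |
| spring | 2.08 | 21.5 |
| spring | 3.00 | 26.4 |
| spring | 4.00 | 33.7 |
| spring | 5.00 | 37.0 |

(standard deviation of a reading: 1 percentage point)

* the flask that comes out highest in amount of Q, in percent of the L charged, or "all alike" when all lie within 1.5 percentage points (grey / green / all alike)
* Q at the end, in percent of the L charged, grey
* Q at the end, in percent of the L charged, green



The winter readings lay between 0% and 2.5% under a scatter of 1 percentage point, while spring climbed to 37.0% by 5.00 d, though those runs differ in L as well as in temperature. I supposed that G might take L one for one in a fast competing step, treated that step as finished, and reckoned with what it leaves. This is the free share, the part of the charged L remaining once the G charge is deducted, and for grey and for green it is 70.0%. Spring's free share of 60.5% lay above its last reading, so the runs did not test this supposition.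

The forecast put grey at 5% (3% to 9%) and green at 97% (70% to 100%), naming green, and judged that “G seems to act as a catalyst rather than a reagent”. I turned the question round. For a tie, green would have had to stop within 1.5 points of grey, yet its free share stood 65 points above the forecast's grey. I therefore agreed on green, but my own figure for green was near 70.0%, lower than the forecast's.

The flasks gave 4.77% in grey and 67.1% in green, so green came out highest.

    L + 2 Q → 3 Q (k = 3.00 × 10⁻⁴ M⁻² s⁻¹, Ea = 67.0 kJ mol⁻¹)
    L → Q (k = 2.30 × 10⁻⁷ s⁻¹, Ea = 104 kJ mol⁻¹)
    L + G → D (k = 4.20 × 10⁻⁵ M⁻¹ s⁻¹, Ea = 53.0 kJ mol⁻¹)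
    Q ⇌ Z (K = 2.10, k = 3.10 × 10⁻⁵ s⁻¹, Ea = 92.0 kJ mol⁻¹, ΔH = −68.0 kJ mol⁻¹)
    (constants at 5 °C)

The largest single effect on the gap between green and grey was what the temperature does to the step from Q to Z: the gap was 62 points as the flasks stood and 19 points in the run with that effect taken away. At the end of green, D held 24.9% of the L charged and G kept 17.1% of its own charge, so 75.1% of the L stood outside D, against the free share of 70.0%.

For green with 1.0 M of L, the free share is 92.5%. Computed, that flask had 93.4% of its L outside D, and Q reached 83.4%.

The data are simulated from invented constants; scatter was added.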